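**Plan**

- Locants used throughout: ring C1 (C=O), C2 (carries CH2CO2Me), C3 (=CH), C4 (CHOH), C5 (CH), C6 (CH2); chain C1′ (ring-bound CH2), C2′ (first vinyl CH).
- Retrosynthesis cuts C1′–C2′ (ring fragment + C19 (E)-alkenyl fragment), then the C2–CH2CO2Me bond and the C2=C3 unsaturation, then reconnects C1′ to C6 as a cyclopropane. The alkenyl fragment is cut at the C3′ methyl/C2′ iodine (carboalumination) and at C4′–C5′ (propargylation of farnesyl bromide).
- Enabling feature: the C1 ketone with its α-carbon C6 and β-carbon C5. Tying C5 and C6 through C1′ gives a bicyclo[4.1.0]heptan-2-one whose exocyclic C6–C1′ bond is aligned with the C=O π system and carries the ring strain. C1′ then accepts the alkenyl group, C6 becomes the enolate carbon and C5 is untouched.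
- Forward: the six-membered ring is bought as a cyclohexenone ketal; cyclopropane fused on (C5–C6–C1′); ketone freed; C2=C3 enone; C2 side arm; enone stored as a β-phenylthio ketone; nickel-catalysed ring-opening alkenylation joins the chain; enone restored; O4 deprotected.
- Stereochemistry: C4 from a CBS reduction; C5 from the OH-directed Simmons–Smith reaction (C1′ cis to O4), kept through the ring opening; E-alkenes from (2E,6E)-farnesyl bromide and a syn-carboalumination.

Key step: step 11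

Remark: compounds 1, 11 and 1-(trimethylsilyl)propyne are taken as commercial. The two temporary centres C2 and C3 in 10 and 18–20 are erased in step 12, and their SMILES show the diastereomer expected from addition anti to the C4 silyloxy group.

**Route**

Step 1
Reactants: 1 1,4-dioxaspiro[4.5]dec-6-en-8-one
Product: 2 (S)-1,4-dioxaspiro[4.5]dec-6-en-8-ol
Conditions: (R)-2-methyl-CBS-oxazaborolidine [(R)-1-methyl-3,3-diphenyltetrahydro-1H,3H-pyrrolo[1,2-c][1,3,2]oxazaborole] (10 mol %), BH3·SMe2, THF, −20 °C; aqueous work-up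
Reagents that add atoms: none
Why: Corey–Bakshi–Shibata reduction delivers hydride 1,2 to the enone with the alkenyl arm as the large group, so the (R)-catalyst should give the (S)-carbinol that becomes C4 (the enantiomeric catalyst would serve if the sense proved opposite).

Step 2
Reactants: 2 (S)-1,4-dioxaspiro[4.5]dec-6-en-8-ol
Product: 4 (1S,5S,6R)-5-hydroxybicyclo[4.1.0]heptan-2-one, via cyclopropanated ketal 3 (not isolated)
Conditions: Et2Zn, CH2I2, CH2Cl2, 0 °C → rt; then 1 M HCl, THF, rt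
Reagents that add atoms: diiodomethane (ICI); water (O)
Why: Hydroxyl-directed Simmons–Smith (Furukawa) cyclopropanation delivers the methylene to the alkene face syn to the zinc alkoxide, which sets C5 with C1′ cis to the C4 oxygen, and dilute acid then hydrolyses the dioxolane to the ketone without ionising the cyclopropyl carbinol.

Step 3
Reactants: 4 (1S,5S,6R)-5-hydroxybicyclo[4.1.0]heptan-2-one
Product: 5 (1S,5S,6R)-5-[(tert-butyldimethylsilyl)oxy]bicyclo[4.1.0]heptan-2-one
Conditions: TBSCl, imidazole, DMF, rt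
Reagents that add atoms: tert-butyldimethylsilyl chloride (CC(C)(C)[Si](C)(C)Cl)
Why: Standard silylation of the secondary alcohol protects O4 through the enolate, iodination and organozinc steps.

Step 4
Reactants: 5 (1S,5S,6R)-5-[(tert-butyldimethylsilyl)oxy]bicyclo[4.1.0]heptan-2-one
Product: 7 (1S,5S,6R)-5-[(tert-butyldimethylsilyl)oxy]bicyclo[4.1.0]hept-3-en-2-one, via silyl enol ether 6 (not isolated)
Conditions: LDA, THF, −78 °C, then Me3SiCl; Pd(OAc)2 (1.05 equiv), MeCN, rt
Reagents that add atoms: none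
Why: Saegusa–Ito oxidation: the ketone can enolise only toward C2 because the other α-carbon (C6) is a cyclopropane CH, so the silyl enol ether and hence the C2=C3 enone form regiospecifically.

Step 5
Reactants: 7 (1S,5S,6R)-5-[(tert-butyldimethylsilyl)oxy]bicyclo[4.1.0]hept-3-en-2-one
Product: 8 (1S,5R,6R)-5-[(tert-butyldimethylsilyl)oxy]-3-iodobicyclo[4.1.0]hept-3-en-2-one
Conditions: I2, pyridine/CH2Cl2, 0 °C → rt
Reagents that add atoms: iodine (II)
Why: Pyridine-mediated α-iodination of an enone (conjugate addition of pyridine, iodination of the enolate, elimination) puts iodine on C2, a reaction type well precedented on 4-silyloxycyclohexenones.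

Step 6
Reactants: 8 (1S,5R,6R)-5-[(tert-butyldimethylsilyl)oxy]-3-iodobicyclo[4.1.0]hept-3-en-2-one
Product: 9 methyl 2-[(1S,5R,6R)-5-[(tert-butyldimethylsilyl)oxy]-2-oxobicyclo[4.1.0]hept-3-en-3-yl]acetate
Conditions: BrZnCH2CO2Me (from methyl bromoacetate and Zn dust, THF), Pd(PPh3)4 (5 mol %), THF/DMPU, 40 °C
Reagents that add atoms: methyl bromoacetate (COC(=O)CBr)
Why: Negishi-type cross-coupling of the Reformatsky reagent with the α-iodoenone (oxidative addition of zerovalent palladium into the vinyl C–I bond, transmetalation of the zinc ester enolate, reductive elimination) installs the CH2CO2Me arm on C2.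

Step 7
Reactants: 9 methyl 2-[(1S,5R,6R)-5-[(tert-butyldimethylsilyl)oxy]-2-oxobicyclo[4.1.0]hept-3-en-3-yl]acetate
Product: 10 methyl 2-[(1S,3S,4R,5R,6R)-5-[(tert-butyldimethylsilyl)oxy]-2-oxo-4-(phenylsulfanyl)bicyclo[4.1.0]heptan-3-yl]acetate
Conditions: PhSH, Et3N (cat.), CH2Cl2, 0 °C → rt
Reagents that add atoms: thiophenol (Sc1ccccc1)
Why: Thia-Michael addition of thiophenol at C3 (the usual thiol protection of an enone, expected anti to the C4 silyloxy group) stores C2=C3 as a β-phenylthio ketone, so that the only acceptor left is the cyclopropyl ketone.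

Step 8
Reactants: 11 (2E,6E)-farnesyl bromide
Product: 12 trimethyl[(5E,9E)-6,10,14-trimethylpentadeca-5,9,13-trien-1-yn-1-yl]silane
Conditions: 1-(trimethylsilyl)propyne, n-BuLi, THF, −78 °C; then 11, −78 → 0 °C
Reagents that add atoms: 1-(trimethylsilyl)propyne (CC#C[Si](C)(C)C)
Why: SN2 alkylation of the propargylic lithium reagent by the primary allylic bromide extends the chain by three carbons without touching the E-alkenes.

Step 9
Reactants: 12 trimethyl[(5E,9E)-6,10,14-trimethylpentadeca-5,9,13-trien-1-yn-1-yl]silane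
Product: 13 (5E,9E)-6,10,14-trimethylpentadeca-5,9,13-trien-1-yne
Conditions: K2CO3 (cat.), MeOH, rt
Reagents that add atoms: none
Why: Base-catalysed methanolysis of the C(sp)–Si bond frees the terminal alkyne.

Step 10
Reactants: 13 (5E,9E)-6,10,14-trimethylpentadeca-5,9,13-trien-1-yne
Product: 15 (1E,5E,9E)-1-iodo-2,6,10,14-tetramethylpentadeca-1,5,9,13-tetraene, via alkenylalane 14 (not isolated)
Conditions: Me3Al, Cp2ZrCl2 (25 mol %), CH2Cl2, 0 °C → rt; then I2, THF, −30 → 0 °C
Reagents that add atoms: trimethylaluminium (C[Al](C)C); iodine (II)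
Why: Negishi zirconium-catalysed carboalumination adds methyl and aluminium syn across the terminal alkyne with aluminium on the terminal carbon, and iodinolysis with retention gives the (E)-trisubstituted vinyl iodide while the isolated trisubstituted alkenes stay inert.

Step 11
Reactants: 10 methyl 2-[(1S,3S,4R,5R,6R)-5-[(tert-butyldimethylsilyl)oxy]-2-oxo-4-(phenylsulfanyl)bicyclo[4.1.0]heptan-3-yl]acetate; 15 (1E,5E,9E)-1-iodo-2,6,10,14-tetramethylpentadeca-1,5,9,13-tetraene
Product: 19 methyl 2-[(1S,2R,3R,4R)-3-[(tert-butyldimethylsilyl)oxy]-6-oxo-2-(phenylsulfanyl)-4-[(2E,6E,10E)-3,7,11,15-tetramethylhexadeca-2,6,10,14-tetraen-1-yl]cyclohexyl]acetate, via alkenyllithium 16 (not isolated), via alkenylzinc chloride 17 (not isolated), via trimethylsilyl enol ether 18 (not isolated)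
Conditions: 15, t-BuLi (2 equiv), Et2O, −78 °C; ZnCl2 (THF), −78 → 0 °C; then 10, NiCl2(dme) (10 mol %), 2,2':6',2''-terpyridine (10 mol %), Me3SiCl, THF/NMP, 25 °C; then 1 M HCl, THF, 0 °C
Reagents that add atoms: none
Why: Strain-release cross-coupling: a reduced terpyridine-ligated monovalent nickel species (formed from NiCl2 by the organozinc) attacks the unsubstituted cyclopropane carbon C1′ while electron density flows into the C1 carbonyl, so the exocyclic C6–C1′ bond breaks to give a C1′-alkylnickel whose O-bound enolate is trapped by Me3SiCl as the C1=C6 silyl enol ether 18, and transmetalation from alkenylzinc 17 followed by C(sp3)–C(sp2) reductive elimination forges C1′–C2′ with retention of the E geometry. The closest known reaction type is the NiCl2/terpyridine-catalysed ring-opening cross-coupling of cyclopropyl ketones with organozinc reagents and Me3SiCl to γ-substituted silyl enol ethers, the catalytic counterpart of cuprate homoconjugate addition. No ring is closed; the three-membered ring is opened and its strain (about 27 kcal/mol) drives the step. No stereocentre is made: C5 is a spectator (bond formed at C1′, bond broken C6–C1′), so the configuration fixed in step 2 is carried over, and C6 becomes CH2 on hydrolysis. The step needs cleavage of the exocyclic C6–C1′ bond over the ring-fusion C5–C6 bond, which the bicyclo[4.1.0]heptan-2-one secures through the better overlap of the exocyclic bond with the carbonyl π system and the unhindered CH2 terminus. It also needs the organozinc and nickel to ignore the enone, which is why C2=C3 is held as the β-phenylthio ketone.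

Step 12
Reactants: 19 methyl 2-[(1S,2R,3R,4R)-3-[(tert-butyldimethylsilyl)oxy]-6-oxo-2-(phenylsulfanyl)-4-[(2E,6E,10E)-3,7,11,15-tetramethylhexadeca-2,6,10,14-tetraen-1-yl]cyclohexyl]acetate
Product: 21 methyl 2-[(3R,4R)-3-[(tert-butyldimethylsilyl)oxy]-6-oxo-4-[(2E,6E,10E)-3,7,11,15-tetramethylhexadeca-2,6,10,14-tetraen-1-yl]cyclohex-1-en-1-yl]acetate, via sulfoxide 20 (not isolated)
Conditions: 2-(phenylsulfonyl)-3-phenyloxaziridine (1.05 equiv), CH2Cl2, 0 °C; then Et3N, 25 °C
Reagents that add atoms: none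
Why: Chemoselective sulfide-to-sulfoxide oxidation by the neutral oxaziridine (which should not epoxidise isolated alkenes) is followed by base-promoted β-elimination of benzenesulfenate from the β-sulfinyl ketone, and because the leaving group sits on C3 the double bond can only form between C2 and C3.

Step 13
Reactants: 21 methyl 2-[(3R,4R)-3-[(tert-butyldimethylsilyl)oxy]-6-oxo-4-[(2E,6E,10E)-3,7,11,15-tetramethylhexadeca-2,6,10,14-tetraen-1-yl]cyclohex-1-en-1-yl]acetate
Product: 22 methyl 2-[(3R,4R)-3-hydroxy-6-oxo-4-[(2E,6E,10E)-3,7,11,15-tetramethylhexadeca-2,6,10,14-tetraen-1-yl]cyclohex-1-en-1-yl]acetate (CNP0274044.1)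
Conditions: HF·pyridine, THF/pyridine, 0 °C → rt
Reagents that add atoms: none
Why: Fluoride-mediated cleavage of the secondary TBS ether under buffered conditions should spare the γ-hydroxy enone (no strong base, no strong acid) and the polyene.

**Compound list**

1 | 1,4-dioxaspiro[4.5]dec-6-en-8-one | O=C1C=CC2(CC1)OCCO2 | starting material
2 | (S)-1,4-dioxaspiro[4.5]dec-6-en-8-ol | O1CCOC12CC[C@H](O)C=C2 | intermediate
3 | (1S,5S,6R)-spiro[bicyclo[4.1.0]heptane-2,2'-[1,3]dioxolan]-5-ol (OH cis to the cyclopropane CH2) | O1CCOC12CC[C@H](O)[C@@H]3C[C@H]23 | intermediate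
4 | (1S,5S,6R)-5-hydroxybicyclo[4.1.0]heptan-2-one (OH cis to the cyclopropane CH2) | O=C1CC[C@H](O)[C@@H]2C[C@H]12 | intermediate
5 | (1S,5S,6R)-5-[(tert-butyldimethylsilyl)oxy]bicyclo[4.1.0]heptan-2-one | O=C1CC[C@H](O[Si](C)(C)C(C)(C)C)[C@@H]2C[C@H]12 | intermediate
6 | (1S,5S,6R)-5-[(tert-butyldimethylsilyl)oxy]-2-[(trimethylsilyl)oxy]bicyclo[4.1.0]hept-2-ene | C[Si](C)(C)OC1=CC[C@H](O[Si](C)(C)C(C)(C)C)[C@@H]2C[C@H]12 | intermediate
7 | (1S,5S,6R)-5-[(tert-butyldimethylsilyl)oxy]bicyclo[4.1.0]hept-3-en-2-one | O=C1C=C[C@H](O[Si](C)(C)C(C)(C)C)[C@@H]2C[C@H]12 | intermediate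
8 | (1S,5R,6R)-5-[(tert-butyldimethylsilyl)oxy]-3-iodobicyclo[4.1.0]hept-3-en-2-one | O=C1C(I)=C[C@H](O[Si](C)(C)C(C)(C)C)[C@@H]2C[C@H]12 | intermediate
9 | methyl 2-[(1S,5R,6R)-5-[(tert-butyldimethylsilyl)oxy]-2-oxobicyclo[4.1.0]hept-3-en-3-yl]acetate | COC(=O)CC1=C[C@H](O[Si](C)(C)C(C)(C)C)[C@@H]2C[C@@H]2C1=O | intermediate
10 | methyl 2-[(1S,3S,4R,5R,6R)-5-[(tert-butyldimethylsilyl)oxy]-2-oxo-4-(phenylsulfanyl)bicyclo[4.1.0]heptan-3-yl]acetate | COC(=O)C[C@@H]1[C@@H](Sc2ccccc2)[C@H](O[Si](C)(C)C(C)(C)C)[C@@H]2C[C@@H]2C1=O | intermediate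
11 | (2E,6E)-farnesyl bromide [(2E,6E)-1-bromo-3,7,11-trimethyldodeca-2,6,10-triene] | BrC/C=C(\C)CC/C=C(\C)CCC=C(C)C | starting material
12 | trimethyl[(5E,9E)-6,10,14-trimethylpentadeca-5,9,13-trien-1-yn-1-yl]silane | C[Si](C)(C)C#CCC/C=C(\C)CC/C=C(\C)CCC=C(C)C | intermediate
13 | (5E,9E)-6,10,14-trimethylpentadeca-5,9,13-trien-1-yne | C#CCC/C=C(\C)CC/C=C(\C)CCC=C(C)C | intermediate
14 | dimethyl[(1E,5E,9E)-2,6,10,14-tetramethylpentadeca-1,5,9,13-tetraen-1-yl]alumane | C[Al](C)/C=C(\C)CC/C=C(\C)CC/C=C(\C)CCC=C(C)C | intermediate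
15 | (1E,5E,9E)-1-iodo-2,6,10,14-tetramethylpentadeca-1,5,9,13-tetraene | I/C=C(\C)CC/C=C(\C)CC/C=C(\C)CCC=C(C)C | intermediate
16 | [(1E,5E,9E)-2,6,10,14-tetramethylpentadeca-1,5,9,13-tetraen-1-yl]lithium | [Li]/C=C(\C)CC/C=C(\C)CC/C=C(\C)CCC=C(C)C | intermediate
17 | chloro[(1E,5E,9E)-2,6,10,14-tetramethylpentadeca-1,5,9,13-tetraen-1-yl]zinc | Cl[Zn]/C=C(\C)CC/C=C(\C)CC/C=C(\C)CCC=C(C)C | intermediate
18 | methyl 2-[(1S,4R,5R,6R)-5-[(tert-butyldimethylsilyl)oxy]-6-(phenylsulfanyl)-4-[(2E,6E,10E)-3,7,11,15-tetramethylhexadeca-2,6,10,14-tetraen-1-yl]-2-[(trimethylsilyl)oxy]cyclohex-2-en-1-yl]acetate (C1=C6 silyl enol ether of 19) | COC(=O)C[C@@H]1[C@@H](Sc2ccccc2)[C@H](O[Si](C)(C)C(C)(C)C)[C@H](C/C=C(\C)CC/C=C(\C)CC/C=C(\C)CCC=C(C)C)C=C1O[Si](C)(C)C | intermediate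
19 | methyl 2-[(1S,2R,3R,4R)-3-[(tert-butyldimethylsilyl)oxy]-6-oxo-2-(phenylsulfanyl)-4-[(2E,6E,10E)-3,7,11,15-tetramethylhexadeca-2,6,10,14-tetraen-1-yl]cyclohexyl]acetate | COC(=O)C[C@@H]1[C@@H](Sc2ccccc2)[C@H](O[Si](C)(C)C(C)(C)C)[C@H](C/C=C(\C)CC/C=C(\C)CC/C=C(\C)CCC=C(C)C)CC1=O | intermediate
20 | methyl 2-[(1S,2R,3R,4R)-3-[(tert-butyldimethylsilyl)oxy]-6-oxo-2-(phenylsulfinyl)-4-[(2E,6E,10E)-3,7,11,15-tetramethylhexadeca-2,6,10,14-tetraen-1-yl]cyclohexyl]acetate (either configuration at sulfur) | COC(=O)C[C@@H]1[C@@H](S(=O)c2ccccc2)[C@H](O[Si](C)(C)C(C)(C)C)[C@H](C/C=C(\C)CC/C=C(\C)CC/C=C(\C)CCC=C(C)C)CC1=O | intermediate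
21 | methyl 2-[(3R,4R)-3-[(tert-butyldimethylsilyl)oxy]-6-oxo-4-[(2E,6E,10E)-3,7,11,15-tetramethylhexadeca-2,6,10,14-tetraen-1-yl]cyclohex-1-en-1-yl]acetate | COC(=O)CC1=C[C@H](O[Si](C)(C)C(C)(C)C)[C@H](C/C=C(\C)CC/C=C(\C)CC/C=C(\C)CCC=C(C)C)CC1=O | intermediate
22 | methyl 2-[(3R,4R)-3-hydroxy-6-oxo-4-[(2E,6E,10E)-3,7,11,15-tetramethylhexadeca-2,6,10,14-tetraen-1-yl]cyclohex-1-en-1-yl]acetate | COC(=O)CC1=C[C@H](O)[C@H](C/C=C(\C)CC/C=C(\C)CC/C=C(\C)CCC=C(C)C)CC1=O | target

**Count and risks**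

Total step count: 13. Longest linear sequence: 10 steps (steps 1–7, then 11–13).

Steps most likely to fail:

1. Step 11. The C–C activation of the hindered, α-branched cyclopropyl ketone may be slow, the primary alkylnickel may lose a β-hydride before transmetalation, or nickel may cleave the C–S bond. The fallback sets out from 9 and comes back at 21, and it needs neither the thiol mask nor step 12. Me3SiI (CH2Cl2, −40 °C) should add iodide reversibly to the enone but irreversibly to C1′, opening the cyclopropane to the 2-silyloxydiene iodide F1; aqueous work-up should give the iodomethyl enone F2. Zinc insertion (Zn dust, LiCl, THF) would give the alkylzinc iodide F3, and a Pd(PPh3)4-catalysed Negishi coupling of F3 with vinyl iodide 15 would form the same C1′–C2′ bond, with the ring now as the nucleophile, and deliver 21.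

2. Step 6. The zinc ester enolate may add 1,2 to the cross-conjugated ketone, or the iodide may be lost reductively before coupling. The fallback sets out from 7 and comes back at 10, replacing steps 5–7. Thiophenol/Et3N addition to 7 would give the β-phenylthio ketone F4; its lithium enolate (LDA, THF, −78 °C), which can form only toward C2, would be alkylated with methyl bromoacetate (DMPU, −78 → −40 °C) to give 10.

3. Step 12. Oxidation may spill over to the trisubstituted alkenes, or the base may move the new double bond out of the ring into conjugation with the ester. The fallback sets out from 10 and comes back at 21, placing the oxidant before the polyene arrives. mCPBA (2.1 equiv, NaHCO3, CH2Cl2, 0 °C) would convert 10 into the sulfone F5. The nickel coupling of step 11 with alkenylzinc 17 would give the silyl enol ether F6 and, after acidic work-up, the ketone sulfone F7. Et3N (CH2Cl2, rt) would then expel benzenesulfinate by β-elimination to give 21 without any oxidant.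

Further compounds

F1 | step 11 | methyl 2-[(3S,4R)-3-[(tert-butyldimethylsilyl)oxy]-4-(iodomethyl)-6-[(trimethylsilyl)oxy]cyclohexa-1,5-dien-1-yl]acetate | COC(=O)CC1=C[C@H](O[Si](C)(C)C(C)(C)C)[C@H](CI)C=C1O[Si](C)(C)C
F2 | step 11 | methyl 2-[(3S,4R)-3-[(tert-butyldimethylsilyl)oxy]-4-(iodomethyl)-6-oxocyclohex-1-en-1-yl]acetate | COC(=O)CC1=C[C@H](O[Si](C)(C)C(C)(C)C)[C@H](CI)CC1=O
F3 | step 11 | {[(1R,2S)-2-[(tert-butyldimethylsilyl)oxy]-4-(2-methoxy-2-oxoethyl)-5-oxocyclohex-3-en-1-yl]methyl}(iodo)zinc | COC(=O)CC1=C[C@H](O[Si](C)(C)C(C)(C)C)[C@H](C[Zn]I)CC1=O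
F4 | step 6 | (1S,4R,5R,6R)-5-[(tert-butyldimethylsilyl)oxy]-4-(phenylsulfanyl)bicyclo[4.1.0]heptan-2-one | O=C1C[C@@H](Sc2ccccc2)[C@H](O[Si](C)(C)C(C)(C)C)[C@@H]2C[C@H]12
F5 | step 12 | methyl 2-[(1S,3S,4R,5R,6R)-5-[(tert-butyldimethylsilyl)oxy]-2-oxo-4-(phenylsulfonyl)bicyclo[4.1.0]heptan-3-yl]acetate | COC(=O)C[C@@H]1[C@@H](S(=O)(=O)c2ccccc2)[C@H](O[Si](C)(C)C(C)(C)C)[C@@H]2C[C@@H]2C1=O
F6 | step 12 | methyl 2-[(1S,4R,5R,6R)-5-[(tert-butyldimethylsilyl)oxy]-6-(phenylsulfonyl)-4-[(2E,6E,10E)-3,7,11,15-tetramethylhexadeca-2,6,10,14-tetraen-1-yl]-2-[(trimethylsilyl)oxy]cyclohex-2-en-1-yl]acetate | COC(=O)C[C@@H]1[C@@H](S(=O)(=O)c2ccccc2)[C@H](O[Si](C)(C)C(C)(C)C)[C@H](C/C=C(\C)CC/C=C(\C)CC/C=C(\C)CCC=C(C)C)C=C1O[Si](C)(C)C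
F7 | step 12 | methyl 2-[(1S,2R,3R,4R)-3-[(tert-butyldimethylsilyl)oxy]-6-oxo-2-(phenylsulfonyl)-4-[(2E,6E,10E)-3,7,11,15-tetramethylhexadeca-2,6,10,14-tetraen-1-yl]cyclohexyl]acetate | COC(=O)C[C@@H]1[C@@H](S(=O)(=O)c2ccccc2)[C@H](O[Si](C)(C)C(C)(C)C)[C@H](C/C=C(\C)CC/C=C(\C)CC/C=C(\C)CCC=C(C)C)CC1=O
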